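Early in each flask E opens to Z with a half-life of 0.13 min, and from then on D has two exits: round the catalyst to G, or onto G as D.G.

    E → Z (k1 = 0.0894 /s)
    D ⇌ L (K2 = 0.60, k2 = 0.129 /s)
    D + Z ⇌ D.Z (K3 = 44 /M, k3 = 2.85 /M/s)
    D.Z → X (k4 = 0.207 /s)
    X → Z + G (k5 = 0.0356 /s)
    D + G → D.G (k6 = 0.216 /M/s)
in all of them: D 0.050 M; time 6.0 min
- theta: E 7.5 mM
- alpha: E 9.8 mM
- which of these there is most of at the end, counted by the D in it, theta (D / G / D.G / X)
- which of these there is most of at the end, counted by the D in it, alpha (D / G / D.G / X)
- how much there is at the end of the one of these that leads, in percent of the D charged: theta
- how much there is at the end of the one of these that leads, in percent of the D charged: alpha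
- in percentages every species weighs as the D in it: one D.G counts as two
- run time (theta): 6.0 min

We count in fractions of the charge of D and look for the fraction of free D that sets the order of the rate. Taking the round as steady, we call it the pivot (the Michaelis constant over the charge): the free D at which the catalyst turns at 0.5 of its top speed. For theta the pivot is 28.0 % and the top speed 0.273 /min of the charge. Balanced with L, free D starts at 62.5 %, higher than the pivot, so by this reckoning the round in theta opens at 69.1 % of its top speed, with an order in D of about 0.309.

What we carry is the side number, a kind of selectivity factor: the rate of D + G over the rate of the round, at the moment free D stands at the pivot and G at 0.5 of the charge. For theta it is 0.663.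

Now the settings. More E raises the top speed and leaves the pivot alone, so alpha's side number is 0.508. More D raises the side number in proportion. More time should add little, since the first-order tail of theta has a time constant of 1.64 min, the round alone, shorter than the run. Both side numbers lie below one, so we commit to G leading in both flasks, more clearly in alpha, and we give no percentage.

The forecast names G for theta at 46 % (41 % to 51 %) and G for alpha at 56 % (50 % to 62 %), on the grounds that “more catalyst gets G out faster”.

Theta ends with G at 49.7 % and D.G at 40.6 %, alpha with G at 59.6 % and D.G at 36.3 %, so G leads in both. Each setting moved alone by the same factor shifts alpha's G in this order: E (9.8 points), then D (9.3 points), then time (5.4 points). A neighbour of theta holds 0.085 M of D, and there the side number is 1.13, above one. That flask ends with G at 30.3 % and D.G ahead at 53.6 %.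

The constants are assumed; the flask was simulated.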